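**Assumption:** the SMILES is read as the ent-labdane (labdane numbering 4R,5S,9R,10S; ring A = C1–C5 and C10, ring B = C5–C10), and 2-[bis(2,2,2-trifluoroethoxy)phosphoryl]acetic acid (23) is taken as a purchasable reagent.

**Retrosynthetic overview**
1. The (Z)-coumarate is built last on the C19 alcohol 22 (phosphonoacetate, then Still–Gennari olefination). The C9 side chain and C8=CH2 come from the C9 ketone 9 by bromoformylation, Negishi coupling with dienyl iodide 15 and an allyl-diazene transposition.
2. trans-Decalin keto ester 9 ⇐ cis-ketol 7 ⇐ achiral enoate–dione 5. Ring A is closed at the C4–C5 bond by a copper hydride-catalysed enantioselective reductive aldol cyclisation that sets C10 and C4 and leaves a C5 hydroxyl, later replaced by the trans C5–H.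
3. Enabling feature: C10 is a methyl-bearing quaternary carbon flanked in ring B by C5 and C9, so with both at the ketone level it is prochiral with two enantiotopic carbonyls. C4 carries the carboxyl carbon C19, so C4–C5 is the aldol bond of a β-hydroxy ester and C3 is the β-carbon of its enoate.
4. Ring order: ring B is bought as 2-methylcyclohexane-1,3-dione; ring A is closed in step 3; no ring is formed afterwards (the benzene ring arrives with aldehyde 25).

Key step: step 3

**Route**

Step 1
Reactants: 1 2-methylcyclohexane-1,3-dione; 2 prop-2-enal (acrolein)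
Product: 3 3-(1-methyl-2,6-dioxocyclohexyl)propanal
Conditions: H2O, 25 °C
Reagents that add atoms: none
Why: Michael addition of the acidic C2–H of the 1,3-dione to acrolein should give the quaternary carbon (future C10) by C-alkylation, and no stereocentre arises because the two ring carbonyls stay enantiotopic.

Step 2
Reactants: 3 3-(1-methyl-2,6-dioxocyclohexyl)propanal; 4 methyl 2-(triphenyl-λ5-phosphanylidene)propanoate
Product: 5 methyl (2E)-2-methyl-5-(1-methyl-2,6-dioxocyclohexyl)pent-2-enoate
Conditions: CH2Cl2, 25 °C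
Reagents that add atoms: none
Why: Wittig olefination with a stabilised ylide should take the aldehyde and leave the hindered ring ketones, and it gives the (E)-trisubstituted enoate that carries C4, C18 and C19.

Step 3
Reactants: 5 methyl (2E)-2-methyl-5-(1-methyl-2,6-dioxocyclohexyl)pent-2-enoate
Product: 7 methyl (1R,4aR,8aS)-8a-hydroxy-1,4a-dimethyl-5-oxodecahydronaphthalene-1-carboxylate, via silyl ether 6 (not isolated)
Conditions: Cu(OAc)2·H2O (5 mol %), DTBM-SEGPHOS (5.5 mol %), (EtO)2MeSiH (2 equiv), toluene, −40 → 0 °C; then 1 M HCl, THF, 0 °C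
Reagents that add atoms: none
Why: Proposed new method: a bisphosphine-ligated copper hydride adds hydride to C3 of the α-methyl enoate, the resulting tetrasubstituted copper ester enolate at C4 adds to one of the two enantiotopic ring carbonyls (C5), and σ-bond metathesis of the copper aldolate with the silane releases silyl ether 6 and regenerates the hydride. The closest known reaction type is the copper hydride-catalysed domino conjugate reduction/aldol cyclisation of β-monosubstituted enoates tethered to 2-methylcycloalkane-1,3-diones; what has not been shown is the α-methyl enoate, whose enolate makes C4 quaternary between two fully substituted carbons, and the irreversible silylation of the aldolate is what should pull this crowded aldol forward. Ring A closes by a 6-(enolexo)-exo-trig aldol addition that forms the C4–C5 bond. C10 is set by the ligand, which decides whether C5 or C9 is attacked (the ligand enantiomer is chosen for the 4aR series); C5 is set by the three-carbon tether from C10, which forces the new hydroxyl cis to the C10 methyl; C4 is set by the closed chair transition state, in which C19 must sit gauche to the carbonyl oxygen and the alternative with C18 syn-axial to the C10 methyl is the most strained, so the ester should end cis to the hydroxyl and to the C10 methyl. The step needs 1,4-reduction of the enoate to outrun 1,2-reduction of the two ketones and the aldol to outrun protonation: the enoate is the only soft acceptor in the substrate, the ketones are hindered by the adjacent quaternary carbon, and no proton source is present until work-up.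

Step 4
Reactants: 7 methyl (1R,4aR,8aS)-8a-hydroxy-1,4a-dimethyl-5-oxodecahydronaphthalene-1-carboxylate
Product: 8 methyl (1R,4aR)-1,4a-dimethyl-5-oxo-1,2,3,4,4a,5,6,7-octahydronaphthalene-1-carboxylate
Conditions: SOCl2, pyridine, CH2Cl2, −20 → 0 °C
Reagents that add atoms: none
Why: Dehydration of the tertiary alcohol through its chlorosulfite (E2 elimination) can only give the C5=C6 alkene, because C4 and C10 are quaternary and the only β-hydrogens are on C6.

Step 5
Reactants: 8 methyl (1R,4aR)-1,4a-dimethyl-5-oxo-1,2,3,4,4a,5,6,7-octahydronaphthalene-1-carboxylate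
Product: 9 methyl (1R,4aR,8aS)-1,4a-dimethyl-5-oxodecahydronaphthalene-1-carboxylate
Conditions: H2 (50 bar), Pd/C (10%), EtOAc, 25 °C
Reagents that add atoms: none
Why: In this heterogeneous catalytic hydrogenation the axial C19 ester and the C10 methyl shield the same face of the C5=C6 alkene, so hydrogen should add from the other face and set H-5 trans to the C10 methyl (trans-decalin), as in the hydrogenation of 4,4-dimethyl-Δ5-steroids to the 5α series.

Step 6
Reactants: 9 methyl (1R,4aR,8aS)-1,4a-dimethyl-5-oxodecahydronaphthalene-1-carboxylate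
Product: 10 methyl (1R,4aR,8aR)-5-bromo-6-formyl-1,4a-dimethyl-1,2,3,4,4a,7,8,8a-octahydronaphthalene-1-carboxylate
Conditions: PBr3, DMF, CHCl3, 0 → 60 °C; then ice-water
Reagents that add atoms: N,N-dimethylformamide CN(C)C=O; phosphorus tribromide BrP(Br)Br
Why: In this Vilsmeier–Haack–Arnold bromoformylation the ketone can enolise only toward C8, so the formyl carbon (future C17) should enter at C8 and bromide should replace the C9 oxygen.

Step 7
Reactants: 11 2-chlorobuta-1,3-diene (chloroprene); 12 oxirane
Product: 14 3-methylidenepent-4-en-1-ol, via Grignard reagent 13 (not isolated)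
Conditions: Mg, ZnCl2 (cat.), THF, reflux; then oxirane, CuI (cat.), −30 → 0 °C; aq NH4Cl
Reagents that add atoms: none
Why: Grignard formation from chloroprene and SN2 opening of the epoxide should give the homoallylic alcohol with the 2-substituted butadiene already in place.

Step 8
Reactants: 14 3-methylidenepent-4-en-1-ol
Product: 15 5-iodo-3-methylidenepent-1-ene
Conditions: PPh3, I2, imidazole, CH2Cl2, 0 °C, dark
Reagents that add atoms: iodine II
Why: Appel-type iodination converts the primary alcohol to the iodide under neutral conditions that leave the diene untouched.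

Step 9
Reactants: 10 methyl (1R,4aR,8aR)-5-bromo-6-formyl-1,4a-dimethyl-1,2,3,4,4a,7,8,8a-octahydronaphthalene-1-carboxylate; 15 5-iodo-3-methylidenepent-1-ene
Product: 17 methyl (1R,4aR,8aS)-6-formyl-1,4a-dimethyl-5-(3-methylidenepent-4-en-1-yl)-1,2,3,4,4a,7,8,8a-octahydronaphthalene-1-carboxylate, via organozinc iodide 16 (not isolated)
Conditions: Zn dust, LiCl, THF, 25 °C (insertion into 15); then 10, Pd(OAc)2 (2 mol %), SPhos (4 mol %), THF, 45 °C
Reagents that add atoms: none
Why: In this Negishi cross-coupling, oxidative addition to the activated β-bromo enal is easy, the alkylzinc adds neither to the aldehyde nor to the ester, and the bulky electron-rich phosphine should favour reductive elimination over β-hydride elimination at the crowded alkenyl carbon C9.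

Step 10
Reactants: 17 methyl (1R,4aR,8aS)-6-formyl-1,4a-dimethyl-5-(3-methylidenepent-4-en-1-yl)-1,2,3,4,4a,7,8,8a-octahydronaphthalene-1-carboxylate
Product: 18 methyl (1R,4aR,8aS)-1,4a-dimethyl-5-(3-methylidenepent-4-en-1-yl)-6-{(E)-[2-(4-methylbenzenesulfonyl)hydrazinylidene]methyl}-1,2,3,4,4a,7,8,8a-octahydronaphthalene-1-carboxylate
Conditions: TsNHNH2, EtOH, 25 °C
Reagents that add atoms: 4-methylbenzenesulfonohydrazide Cc1ccc(cc1)S(=O)(=O)NN
Why: Hydrazone formation is a condensation that takes only the aldehyde; the hindered ester and the alkenes do not react.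

Step 11
Reactants: 18 methyl (1R,4aR,8aS)-1,4a-dimethyl-5-(3-methylidenepent-4-en-1-yl)-6-{(E)-[2-(4-methylbenzenesulfonyl)hydrazinylidene]methyl}-1,2,3,4,4a,7,8,8a-octahydronaphthalene-1-carboxylate
Product: 21 methyl (1R,4aS,5R,8aS)-1,4a-dimethyl-6-methylidene-5-(3-methylidenepent-4-en-1-yl)decahydronaphthalene-1-carboxylate, via N-borylhydrazine 19 (not isolated), via allyl diazene 20 (not isolated)
Conditions: catecholborane, CHCl3, 0 °C; then NaOAc·3H2O, 60 °C
Reagents that add atoms: none
Why: In this Kabalka reduction of an α,β-unsaturated tosylhydrazone, 1,2-hydride addition, loss of sulfinate and retro-ene loss of N2 from the allyl diazene should move the double bond to C8=C17 and deliver hydrogen to C9 axially on the face opposite the C10 methyl, which places the side chain equatorial and cis to that methyl.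

Step 12
Reactants: 21 methyl (1R,4aS,5R,8aS)-1,4a-dimethyl-6-methylidene-5-(3-methylidenepent-4-en-1-yl)decahydronaphthalene-1-carboxylate
Product: 22 [(1R,4aS,5R,8aS)-1,4a-dimethyl-6-methylidene-5-(3-methylidenepent-4-en-1-yl)decahydronaphthalen-1-yl]methanol
Conditions: LiAlH4, Et2O, 0 → 25 °C; aqueous work-up
Reagents that add atoms: none
Why: Hydride reduction of the ester gives the primary neopentyl alcohol, and the isolated and conjugated C=C bonds are inert to LiAlH4.

Step 13
Reactants: 22 [(1R,4aS,5R,8aS)-1,4a-dimethyl-6-methylidene-5-(3-methylidenepent-4-en-1-yl)decahydronaphthalen-1-yl]methanol; 23 2-[bis(2,2,2-trifluoroethoxy)phosphoryl]acetic acid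
Product: 24 [(1R,4aS,5R,8aS)-1,4a-dimethyl-6-methylidene-5-(3-methylidenepent-4-en-1-yl)decahydronaphthalen-1-yl]methyl 2-[bis(2,2,2-trifluoroethoxy)phosphoryl]acetate
Conditions: DCC, DMAP (cat.), CH2Cl2, 0 → 25 °C
Reagents that add atoms: none
Why: Steglich esterification (carbodiimide activation with DMAP) should acylate the hindered but primary C19 alcohol without touching the alkenes.

Step 14
Reactants: 24 [(1R,4aS,5R,8aS)-1,4a-dimethyl-6-methylidene-5-(3-methylidenepent-4-en-1-yl)decahydronaphthalen-1-yl]methyl 2-[bis(2,2,2-trifluoroethoxy)phosphoryl]acetate; 25 4-{[tert-butyl(dimethyl)silyl]oxy}benzaldehyde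
Product: 27 [(1R,4aS,5R,8aS)-1,4a-dimethyl-6-methylidene-5-(3-methylidenepent-4-en-1-yl)decahydronaphthalen-1-yl]methyl (2Z)-3-(4-{[tert-butyl(dimethyl)silyl]oxy}phenyl)prop-2-enoate, via potassium phosphonate carbanion 26 (not isolated)
Conditions: KN(SiMe3)2, 18-crown-6, THF, −78 °C; then 25, −78 °C, dark
Reagents that add atoms: none
Why: The Still–Gennari variant of the Horner–Wadsworth–Emmons olefination, with a bis(trifluoroethyl) phosphonate and a dissociated potassium counter-ion, should give the kinetic (Z)-alkene with an aromatic aldehyde.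

Step 15
Reactants: 27 [(1R,4aS,5R,8aS)-1,4a-dimethyl-6-methylidene-5-(3-methylidenepent-4-en-1-yl)decahydronaphthalen-1-yl]methyl (2Z)-3-(4-{[tert-butyl(dimethyl)silyl]oxy}phenyl)prop-2-enoate
Product: 28 [(1R,4aS,5R,8aS)-1,4a-dimethyl-6-methylidene-5-(3-methylidenepent-4-en-1-yl)decahydronaphthalen-1-yl]methyl (2Z)-3-(4-hydroxyphenyl)prop-2-enoate
Conditions: Bu4NF, AcOH, THF, 0 °C, dark
Reagents that add atoms: none
Why: Fluoride-mediated cleavage of the aryl silyl ether, buffered with acetic acid so that the phenoxide is protonated at once, should leave the ester and the (Z)-alkene unchanged.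

**Compound list**
1 | 2-methylcyclohexane-1,3-dione | CC1C(=O)CCCC1=O | starting material
2 | prop-2-enal (acrolein) | C=CC=O | starting material
3 | 3-(1-methyl-2,6-dioxocyclohexyl)propanal | O=CCCC1(C)C(=O)CCCC1=O | intermediate
4 | methyl 2-(triphenyl-λ5-phosphanylidene)propanoate | COC(=O)C(C)=P(c1ccccc1)(c1ccccc1)c1ccccc1 | starting material
5 | methyl (2E)-2-methyl-5-(1-methyl-2,6-dioxocyclohexyl)pent-2-enoate | COC(=O)/C(C)=C/CCC1(C)C(=O)CCCC1=O | intermediate
6 | methyl (1R,4aR,8aS)-8a-{[diethoxy(methyl)silyl]oxy}-1,4a-dimethyl-5-oxodecahydronaphthalene-1-carboxylate | O=C1CCC[C@@]2(O[Si](C)(OCC)OCC)[C@](C)(C(=O)OC)CCC[C@@]12C | intermediate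
7 | methyl (1R,4aR,8aS)-8a-hydroxy-1,4a-dimethyl-5-oxodecahydronaphthalene-1-carboxylate (cis-fused; hydroxyl, 4a-methyl and ester on one face) | O=C1CCC[C@@]2(O)[C@](C)(C(=O)OC)CCC[C@@]12C | intermediate
8 | methyl (1R,4aR)-1,4a-dimethyl-5-oxo-1,2,3,4,4a,5,6,7-octahydronaphthalene-1-carboxylate | O=C1CCC=C2[C@](C)(C(=O)OC)CCC[C@@]12C | intermediate
9 | methyl (1R,4aR,8aS)-1,4a-dimethyl-5-oxodecahydronaphthalene-1-carboxylate (trans-fused) | O=C1CCC[C@@H]2[C@](C)(C(=O)OC)CCC[C@@]12C | intermediate
10 | methyl (1R,4aR,8aR)-5-bromo-6-formyl-1,4a-dimethyl-1,2,3,4,4a,7,8,8a-octahydronaphthalene-1-carboxylate | BrC1=C(C=O)CC[C@@H]2[C@](C)(C(=O)OC)CCC[C@@]12C | intermediate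
11 | 2-chlorobuta-1,3-diene | C=CC(Cl)=C | starting material
12 | oxirane | C1CO1 | starting material
13 | chloro(buta-1,3-dien-2-yl)magnesium | C=CC(=C)[Mg]Cl | intermediate
14 | 3-methylidenepent-4-en-1-ol | C=CC(=C)CCO | intermediate
15 | 5-iodo-3-methylidenepent-1-ene | C=CC(=C)CCI | intermediate
16 | iodo(3-methylidenepent-4-en-1-yl)zinc | C=CC(=C)CC[Zn]I | intermediate
17 | methyl (1R,4aR,8aS)-6-formyl-1,4a-dimethyl-5-(3-methylidenepent-4-en-1-yl)-1,2,3,4,4a,7,8,8a-octahydronaphthalene-1-carboxylate | C=CC(=C)CCC1=C(C=O)CC[C@@H]2[C@](C)(C(=O)OC)CCC[C@@]12C | intermediate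
18 | (E)-tosylhydrazone of 17 | C=CC(=C)CCC1=C(/C=N/NS(=O)(=O)c3ccc(C)cc3)CC[C@@H]2[C@](C)(C(=O)OC)CCC[C@@]12C | intermediate
19 | methyl (1R,4aR,8aS)-6-{[1-(1,3,2-benzodioxaborol-2-yl)-2-(4-methylbenzenesulfonyl)hydrazinyl]methyl}-1,4a-dimethyl-5-(3-methylidenepent-4-en-1-yl)-1,2,3,4,4a,7,8,8a-octahydronaphthalene-1-carboxylate | C=CC(=C)CCC1=C(CN(B3Oc4ccccc4O3)NS(=O)(=O)c3ccc(C)cc3)CC[C@@H]2[C@](C)(C(=O)OC)CCC[C@@]12C | intermediate
20 | methyl (1R,4aR,8aS)-6-(diazenylmethyl)-1,4a-dimethyl-5-(3-methylidenepent-4-en-1-yl)-1,2,3,4,4a,7,8,8a-octahydronaphthalene-1-carboxylate | C=CC(=C)CCC1=C(CN=N)CC[C@@H]2[C@](C)(C(=O)OC)CCC[C@@]12C | intermediate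
21 | methyl (1R,4aS,5R,8aS)-1,4a-dimethyl-6-methylidene-5-(3-methylidenepent-4-en-1-yl)decahydronaphthalene-1-carboxylate | C=CC(=C)CC[C@@H]1C(=C)CC[C@@H]2[C@](C)(C(=O)OC)CCC[C@@]12C | intermediate
22 | [(1R,4aS,5R,8aS)-1,4a-dimethyl-6-methylidene-5-(3-methylidenepent-4-en-1-yl)decahydronaphthalen-1-yl]methanol | C=CC(=C)CC[C@@H]1C(=C)CC[C@@H]2[C@](C)(CO)CCC[C@@]12C | intermediate
23 | 2-[bis(2,2,2-trifluoroethoxy)phosphoryl]acetic acid | OC(=O)CP(=O)(OCC(F)(F)F)OCC(F)(F)F | starting material
24 | [(1R,4aS,5R,8aS)-1,4a-dimethyl-6-methylidene-5-(3-methylidenepent-4-en-1-yl)decahydronaphthalen-1-yl]methyl 2-[bis(2,2,2-trifluoroethoxy)phosphoryl]acetate | C=CC(=C)CC[C@@H]1C(=C)CC[C@@H]2[C@](C)(COC(=O)CP(=O)(OCC(F)(F)F)OCC(F)(F)F)CCC[C@@]12C | intermediate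
25 | 4-{[tert-butyl(dimethyl)silyl]oxy}benzaldehyde | CC(C)(C)[Si](C)(C)Oc1ccc(C=O)cc1 | starting material
26 | potassium salt of the phosphonate carbanion of 24 | C=CC(=C)CC[C@@H]1C(=C)CC[C@@H]2[C@](C)(COC(=O)[CH-]P(=O)(OCC(F)(F)F)OCC(F)(F)F)CCC[C@@]12C.[K+] | intermediate
27 | [(1R,4aS,5R,8aS)-1,4a-dimethyl-6-methylidene-5-(3-methylidenepent-4-en-1-yl)decahydronaphthalen-1-yl]methyl (2Z)-3-(4-{[tert-butyl(dimethyl)silyl]oxy}phenyl)prop-2-enoate | C=CC(=C)CC[C@@H]1C(=C)CC[C@@H]2[C@](C)(COC(=O)/C=C\c3ccc(O[Si](C)(C)C(C)(C)C)cc3)CCC[C@@]12C | intermediate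
28 | [(1R,4aS,5R,8aS)-1,4a-dimethyl-6-methylidene-5-(3-methylidenepent-4-en-1-yl)decahydronaphthalen-1-yl]methyl (2Z)-3-(4-hydroxyphenyl)prop-2-enoate | C=CC(=C)CC[C@@H]1C(=C)CC[C@@H]2[C@](C)(COC(=O)/C=C\c3ccc(O)cc3)CCC[C@@]12C | target

**Step count and risks**

Total step count: 15. Longest linear sequence: 13 (steps 1–6 and 9–15; steps 7 and 8 make the side-chain fragment).

Three steps most likely to fail:

1. Step 3 (the proposed method). The copper hydride may reduce a ring ketone, the crowded copper enolate may fail to add to the hindered carbonyl so that only conjugate reduction is seen after work-up, the ligand may discriminate poorly between the enantiotopic carbonyls, or the chelated transition state may not control C4. The fallback uses known chemistry and sets C4 and C5 by reductive alkylation instead of by the aldol. It sets out from aldehyde 3: Wittig olefination with methyl (triphenylphosphoranylidene)acetate (CH2Cl2, 25 °C) gives methyl (2E)-5-(1-methyl-2,6-dioxocyclohexyl)pent-2-enoate F1, the β-monosubstituted enoate for which the copper hydride domino reduction/aldol desymmetrisation is established. Under the conditions of step 3 this should give methyl (1R,4aR,8aR)-8a-hydroxy-4a-methyl-5-oxodecahydronaphthalene-1-carboxylate F2. Elimination (MsCl, Et3N, then DBU) gives the conjugated ester methyl (4aR)-4a-methyl-5-oxo-2,3,4,4a,5,6,7,8-octahydronaphthalene-1-carboxylate F3, and ketalisation (ethylene glycol, TsOH, benzene, reflux) gives its ethylene ketal F4. Birch-type reductive methylation (Li, NH3, THF, t-BuOH, −78 °C; then MeI) should protonate C5 axially and methylate the ester enolate from the equatorial face, giving the ethylene ketal of compound 9 F5. Aqueous HCl in THF removes the ketal, and the route is rejoined at compound 9.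

2. Step 9. Reductive elimination at the congested tetrasubstituted alkenylpalladium may be slow, so that protodebromination, β-hydride elimination or coordination of the diene to palladium takes over. The fallback changes the bond construction from cross-coupling to carbonyl addition and sets out from ketone 9 and iodide 15. α-Methylenation of 9 (paraformaldehyde, N-methylanilinium trifluoroacetate, THF, reflux) gives methyl (1R,4aR,8aS)-1,4a-dimethyl-6-methylidene-5-oxodecahydronaphthalene-1-carboxylate F6. Iodide 15 with t-BuLi (Et2O, −78 °C) gives (3-methylidenepent-4-en-1-yl)lithium F7, which with CeCl3 gives dichloro(3-methylidenepent-4-en-1-yl)cerium F8. Its 1,2-addition to F6 (THF, −78 °C) should give the tertiary allylic alcohol methyl (1R,4aR,5R,8aS)-5-hydroxy-1,4a-dimethyl-6-methylidene-5-(3-methylidenepent-4-en-1-yl)decahydronaphthalene-1-carboxylate F9. 1,3-Transposition catalysed by Ph3SiOReO3 (Et2O, 0 °C) gives the primary allylic alcohol methyl (1R,4aR,8aS)-6-(hydroxymethyl)-1,4a-dimethyl-5-(3-methylidenepent-4-en-1-yl)-1,2,3,4,4a,7,8,8a-octahydronaphthalene-1-carboxylate F10. Mitsunobu reaction with 2-nitrobenzenesulfonylhydrazide (PPh3, DEAD, THF, −30 °C) gives the N-allyl-N-(2-nitrobenzenesulfonyl)hydrazine F11, which on warming loses the sulfinic acid to give allyl diazene 20; this collapses as in step 11, and the route is rejoined at compound 21.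

3. Step 4. The tertiary chlorosulfite may ionise, and the C5 cation, flanked by two quaternary carbons, may undergo a 1,2-methyl shift from C4 or C10 instead of losing a proton from C6. The fallback removes the hydroxyl by a radical path without an alkene and sets out from ketol 7. Acylation with methyl chlorooxoacetate (DMAP, pyridine, CH2Cl2) gives the mixed oxalate methyl (1R,4aR,8aS)-8a-[(2-methoxy-2-oxoacetyl)oxy]-1,4a-dimethyl-5-oxodecahydronaphthalene-1-carboxylate F12. Bu3SnH with AIBN (toluene, 110 °C; Dolan–MacMillan deoxygenation) should give the C5 radical, which takes hydrogen from the stannane on the face opposite the C10 methyl and the C19 ester. The route is rejoined at compound 9, and step 5 is not needed.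

**Further compounds**
F1 | step 3 | methyl (2E)-5-(1-methyl-2,6-dioxocyclohexyl)pent-2-enoate | COC(=O)/C=C/CCC1(C)C(=O)CCCC1=O
F2 | step 3 | methyl (1R,4aR,8aR)-8a-hydroxy-4a-methyl-5-oxodecahydronaphthalene-1-carboxylate | O=C1CCC[C@@]2(O)[C@H](C(=O)OC)CCC[C@@]12C
F3 | step 3 | methyl (4aR)-4a-methyl-5-oxo-2,3,4,4a,5,6,7,8-octahydronaphthalene-1-carboxylate | O=C1CCCC2=C(C(=O)OC)CCC[C@@]12C
F4 | step 3 | ethylene ketal of F3 | C12(OCCO1)CCCC3=C(C(=O)OC)CCC[C@@]23C
F5 | step 3 | ethylene ketal of compound 9 | C12(OCCO1)CCC[C@@H]3[C@](C)(C(=O)OC)CCC[C@@]23C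
F6 | step 9 | methyl (1R,4aR,8aS)-1,4a-dimethyl-6-methylidene-5-oxodecahydronaphthalene-1-carboxylate | O=C1C(=C)CC[C@@H]2[C@](C)(C(=O)OC)CCC[C@@]12C
F7 | step 9 | (3-methylidenepent-4-en-1-yl)lithium | [Li]CCC(=C)C=C
F8 | step 9 | dichloro(3-methylidenepent-4-en-1-yl)cerium | Cl[Ce](Cl)CCC(=C)C=C
F9 | step 9 | methyl (1R,4aR,5R,8aS)-5-hydroxy-1,4a-dimethyl-6-methylidene-5-(3-methylidenepent-4-en-1-yl)decahydronaphthalene-1-carboxylate | C=CC(=C)CC[C@@]1(O)C(=C)CC[C@@H]2[C@](C)(C(=O)OC)CCC[C@@]12C
F10 | step 9 | methyl (1R,4aR,8aS)-6-(hydroxymethyl)-1,4a-dimethyl-5-(3-methylidenepent-4-en-1-yl)-1,2,3,4,4a,7,8,8a-octahydronaphthalene-1-carboxylate | C=CC(=C)CCC1=C(CO)CC[C@@H]2[C@](C)(C(=O)OC)CCC[C@@]12C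
F11 | step 9 | N-allyl-N-(2-nitrobenzenesulfonyl)hydrazine derived from F10 | C=CC(=C)CCC1=C(CN(N)S(=O)(=O)c3ccccc3[N+](=O)[O-])CC[C@@H]2[C@](C)(C(=O)OC)CCC[C@@]12C
F12 | step 4 | methyl (1R,4aR,8aS)-8a-[(2-methoxy-2-oxoacetyl)oxy]-1,4a-dimethyl-5-oxodecahydronaphthalene-1-carboxylate | O=C1CCC[C@@]2(OC(=O)C(=O)OC)[C@](C)(C(=O)OC)CCC[C@@]12C
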